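Position labels C1–C20 follow kaurane numbering. The target is a 6,7-seco-ent-kaurane: ring A is C1–C5/C10, ring C is C8/C9/C11–C14, and ring D is C8/C13–C16.

**Retrosynthetic overview**
1. Target 16 comes from hydrolysis of its 6,19-anhydride 14; the anhydride is the only masking group in the route.
2. The key cut is C9–C10, which joins two carbonyl β-carbons (C10 is β to C6, C9 is β to C12). C10 is used with reversed polarity as a tertiary β-acyl radical (a homoenolate equivalent, from β-iodide 13) and adds to bicyclic enone 12.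
3. Ring A (4) comes from a Diels–Alder reaction of citraconic anhydride with piperylene, followed by an alkene shift.
4. Ring C (10) comes from a Diels–Alder reaction of an aminosiloxydiene with 2-propargylacrolein, which sets C8. Ring D (12) comes from a 5-exo-dig closure forming C13–C16.
5. Ring order: A and C are built in parallel, then D, then the two halves are joined. Ring B is never formed.

Assumption: the sense of induction drawn for the two chiral catalysts (steps 1 and 4) is taken by analogy; both antipodes of each are commercial, so the mirror-image catalyst is used if the sense proves opposite.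

**Step 1**
Reactants: 1 citraconic anhydride; 2 (E)-penta-1,3-diene
Product: 3 (3aR,7S,7aS)-3a,7-dimethyl-3a,4,7,7a-tetrahydro-2-benzofuran-1,3-dione
Conditions: (S)-3,3-diphenyl-1-(2-methylphenyl)tetrahydro-1H,3H-pyrrolo[1,2-c][1,3,2]oxazaborole (20 mol %), Tf2NH (18 mol %), 2 (3 equiv), CH2Cl2, −40 °C, 48 h
Reagents that add atoms: none
Why: Proposed new method: enantioselective Diels–Alder reaction of an anhydride under cationic oxazaborolidinium catalysis, reasoned from the established use of this Lewis acid with fumarates, quinones and other cyclic Z-dienophiles and from the known Lewis-acid acceleration of anhydride cycloadditions: boron binds the less hindered carbonyl (next to the vinylic C–H), which makes the methyl-bearing β-carbon the most electrophilic site so that it bonds to the unsubstituted diene terminus (1,3-dimethyl pattern), the suprafacial endo addition fixes the cis ring fusion, and the shielded face of the bound dienophile sets C4 and C5 (3aR,7aS).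

**Step 2**
Reactants: 3 (3aR,7S,7aS)-3a,7-dimethyl-3a,4,7,7a-tetrahydro-2-benzofuran-1,3-dione
Product: 4 (3aR,7aS)-3a,7-dimethyl-3a,4,5,7a-tetrahydro-2-benzofuran-1,3-dione
Conditions: RuHCl(CO)(PPh3)3 (3 mol %), toluene, 110 °C, 12 h
Reagents that add atoms: none
Why: Metal-hydride alkene isomerisation (insertion/β-hydride elimination) walks the disubstituted alkene to the more stable trisubstituted C10=C1 position and stops there because a further shift would need a tertiary alkyl–ruthenium species; C4 and C5 are untouched and the now irrelevant C10 centre becomes sp2.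

**Step 3**
Reactants: 5 pent-4-yn-1-ol
Product: 7 2-methylidenepent-4-ynal, via pent-4-ynal 6 (not isolated)
Conditions: TEMPO (10 mol %), PhI(OAc)2 (1.0 equiv), CH2Cl2, rt; then 37% aq HCHO (1.5 equiv), pyrrolidine (20 mol %), i-PrOH, same flask, 40 °C
Reagents that add atoms: formaldehyde, C=O
Why: Oxoammonium (TEMPO) oxidation stops at the aldehyde, and the acetic acid it releases serves as co-catalyst for the amine-catalysed Mannich condensation–elimination (α-methylenation) with formaldehyde; no stereocentre is formed.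

**Step 4**
Reactants: 7 2-methylidenepent-4-ynal; 8 (E)-3-[(tert-butyldimethylsilyl)oxy]-N,N-dimethylbuta-1,3-dien-1-amine
Product: 10 (R)-4-oxo-1-(prop-2-yn-1-yl)cyclohex-2-ene-1-carbaldehyde, via amino silyl enol ether cycloadduct 9 (not isolated)
Conditions: (4R,5R)-2,2-dimethyl-α,α,α′,α′-tetra(1-naphthyl)-1,3-dioxolane-4,5-dimethanol (20 mol %), toluene, −78 °C, 48 h; then AcCl (2 equiv), CH2Cl2, −78 °C to rt
Reagents that add atoms: none
Why: Hydrogen-bond-catalysed Diels–Alder reaction of a 1-amino-3-siloxydiene with an α-substituted acrolein: the nucleophilic CH2 terminus bonds to the acrolein CH2 and the amino-bearing terminus to the α-carbon, the diol-bound formyl group exposes one face and sets the quaternary centre C8 as R, and N-acetylation then expels the amine and the silyl group to unveil the enone.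

**Step 5**
Reactants: 10 (R)-4-oxo-1-(prop-2-yn-1-yl)cyclohex-2-ene-1-carbaldehyde
Product: 11 (R)-4-[(tert-butyldimethylsilyl)oxy]-1-(prop-2-yn-1-yl)cyclohexa-2,4-diene-1-carbaldehyde
Conditions: TBSOTf (1.2 equiv), Et3N (2.0 equiv), CH2Cl2, −78 to 0 °C
Reagents that add atoms: tert-butyldimethylsilyl trifluoromethanesulfonate, CC(C)(C)[Si](C)(C)OS(=O)(=O)C(F)(F)F
Why: Soft enolisation (silyl triflate/amine): C8 is quaternary and the aldehyde has no α-hydrogen, so only the α′-CH2 (C13) can be deprotonated, which gives the cross-conjugated 2-silyloxydiene as a single regioisomer with C8 untouched.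

**Step 6**
Reactants: 11 (R)-4-[(tert-butyldimethylsilyl)oxy]-1-(prop-2-yn-1-yl)cyclohexa-2,4-diene-1-carbaldehyde
Product: 12 (1R,5R)-6-methylidene-4-oxobicyclo[3.2.1]oct-2-ene-1-carbaldehyde
Conditions: Ph3PAuCl (5 mol %), AgBF4 (5 mol %), CH2Cl2/H2O 10:1, rt
Reagents that add atoms: none
Why: Gold-catalysed 5-exo-dig carbocyclisation of a silyl enol ether onto an alkyne (Conia-ene type): C13 attacks the π-acid-activated alkyne, the one-carbon tether allows bonding only on the face that carries the propargyl arm so C13 is set as R, and protodeauration leaves the exocyclic methylene while the C9=C11 enone is regenerated.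

**Step 7 (key step)**
Reactants: 4 (3aR,7aS)-3a,7-dimethyl-3a,4,5,7a-tetrahydro-2-benzofuran-1,3-dione; 12 (1R,5R)-6-methylidene-4-oxobicyclo[3.2.1]oct-2-ene-1-carbaldehyde
Product: 14 (3aR,7S,7aS)-7-[(1R,2S,5R)-1-formyl-6-methylidene-4-oxobicyclo[3.2.1]octan-2-yl]-3a,7-dimethylhexahydro-2-benzofuran-1,3-dione, via tertiary iodide 13 (not isolated)
Conditions: 4 (2.5 equiv), Me3SiI (3 equiv), H2O (1.5 equiv), CH2Cl2, −40 to 0 °C, 1 h; volatiles removed in the same flask at 0 °C; then 12 (1 equiv), NaHCO3 (solid), toluene (0.5 M), (Me3Si)3SiH (3 equiv, syringe pump, 6 h), Et3B (0.3 equiv), air, rt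
Reagents that add atoms: none
Why: Markovnikov hydroiodination (to which any exocyclic or conjugated alkene isomer of 4 also converges) gives the β-iodo anhydride, and iodine-atom abstraction turns C10, normally the electrophilic β-carbon of the C6 acyl group, into a nucleophilic tertiary radical (a one-electron homoenolate equivalent) that adds in a Giese reaction to C9, the electrophilic β-carbon of enone 12, forging the dissonant 1,6-dicarbonyl bond; the radical reacts on the convex face of the cis-fused anhydride, anti to C6/C19 (10S), and the enone is attacked axially from the face opposite the two-carbon C15–C16 bridge (9S), so each partner controls its own new centre.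

**Step 8**
Reactants: 14 (3aR,7S,7aS)-7-[(1R,2S,5R)-1-formyl-6-methylidene-4-oxobicyclo[3.2.1]octan-2-yl]-3a,7-dimethylhexahydro-2-benzofuran-1,3-dione
Product: 16 (1R,2S,3S)-3-[(1R,2S,5R)-1-formyl-6-methylidene-4-oxobicyclo[3.2.1]octan-2-yl]-1,3-dimethylcyclohexane-1,2-dicarboxylic acid, via dilithium dicarboxylate 15 (not isolated)
Conditions: LiOH (3 equiv), THF/H2O 3:1, 0 °C; then 1 M HCl to pH 2 at 0 °C, cold extraction, no heating
Reagents that add atoms: lithium hydroxide, [Li+].[OH-]
Why: Saponification of the cyclic anhydride and cold acidification give the diacid without re-closure; no stereocentre is touched because C5–H lies between two quaternary carbons, the aldehyde has no α-hydrogen and C13 is a bridgehead.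

**Compound list**
1 | citraconic anhydride (3-methylfuran-2,5-dione) | CC1=CC(=O)OC1=O | starting material
2 | (E)-penta-1,3-diene | C/C=C/C=C | starting material
3 | (3aR,7S,7aS)-3a,7-dimethyl-3a,4,7,7a-tetrahydro-2-benzofuran-1,3-dione | C[C@H]1C=CC[C@@]2(C)C(=O)OC(=O)[C@@H]12 | intermediate
4 | (3aR,7aS)-3a,7-dimethyl-3a,4,5,7a-tetrahydro-2-benzofuran-1,3-dione | CC1=CCC[C@@]2(C)C(=O)OC(=O)[C@@H]12 | intermediate
5 | pent-4-yn-1-ol | C#CCCCO | starting material
6 | pent-4-ynal | C#CCCC=O | intermediate
7 | 2-methylidenepent-4-ynal | C#CCC(=C)C=O | intermediate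
8 | (E)-3-[(tert-butyldimethylsilyl)oxy]-N,N-dimethylbuta-1,3-dien-1-amine | CN(C)/C=C/C(=C)O[Si](C)(C)C(C)(C)C | starting material
9 | (1R,2R)-4-[(tert-butyldimethylsilyl)oxy]-2-(dimethylamino)-1-(prop-2-yn-1-yl)cyclohex-3-ene-1-carbaldehyde | C#CC[C@]1(C=O)CCC(O[Si](C)(C)C(C)(C)C)=C[C@H]1N(C)C | intermediate
10 | (R)-4-oxo-1-(prop-2-yn-1-yl)cyclohex-2-ene-1-carbaldehyde | C#CC[C@]1(C=O)CCC(=O)C=C1 | intermediate
11 | (R)-4-[(tert-butyldimethylsilyl)oxy]-1-(prop-2-yn-1-yl)cyclohexa-2,4-diene-1-carbaldehyde | C#CC[C@]1(C=O)CC=C(O[Si](C)(C)C(C)(C)C)C=C1 | intermediate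
12 | (1R,5R)-6-methylidene-4-oxobicyclo[3.2.1]oct-2-ene-1-carbaldehyde | C=C1C[C@]2(C=O)C[C@H]1C(=O)C=C2 | intermediate
13 | (3aR,7aS)-7-iodo-3a,7-dimethylhexahydro-2-benzofuran-1,3-dione (C7 epimers, inconsequential) | CC1(I)CCC[C@@]2(C)C(=O)OC(=O)[C@@H]12 | intermediate
14 | (3aR,7S,7aS)-7-[(1R,2S,5R)-1-formyl-6-methylidene-4-oxobicyclo[3.2.1]octan-2-yl]-3a,7-dimethylhexahydro-2-benzofuran-1,3-dione | C=C1C[C@]2(C=O)C[C@H]1C(=O)C[C@H]2[C@]1(C)CCC[C@@]3(C)C(=O)OC(=O)[C@@H]13 | intermediate
15 | dilithium salt of 16 | C=C1C[C@]2(C=O)C[C@H]1C(=O)C[C@H]2[C@]1(C)CCC[C@@](C)(C(=O)[O-])[C@H]1C(=O)[O-].[Li+].[Li+] | intermediate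
16 | (1R,2S,3S)-3-[(1R,2S,5R)-1-formyl-6-methylidene-4-oxobicyclo[3.2.1]octan-2-yl]-1,3-dimethylcyclohexane-1,2-dicarboxylic acid (CNP0320711.1) | C=C1C[C@]2(C=O)C[C@H]1C(=O)C[C@H]2[C@]1(C)CCC[C@@](C)(C(=O)O)[C@H]1C(=O)O | target

**Step count**
Total steps: 8.
Longest linear sequence: 6 (steps 3–8: 5 → 7 → 10 → 11 → 12 → 14 → 16).

**Steps most likely to fail**

Step 7 (fragment union). A tertiary radical must add next to a bridgehead quaternary carbon. It competes with premature reduction by the silane and with loss of HI from 13.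

The fallback sets out from 4 and 10 and comes back at 14. The bond is made one stage earlier, on monocyclic enone 10. This enone has no 1,1-disubstituted alkene, so it tolerates metal-hydride hydrogen-atom transfer. Alkene 4 and enone 10 with Fe(acac)3 and PhSiH3 in THF/i-PrOH give the monocyclic keto aldehyde F1, the radical adding anti to the propargyl arm. TBSOTf/Et3N then gives the less hindered C12–C13 silyl enol ether F2. Ph3PAuCl/AgBF4 in wet CH2Cl2 closes ring D to 14. This order is the second choice because the ring closure must pass through a conformer with the ring A substituent axial.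

Step 1 (asymmetric cycloaddition of an anhydride). The weakly basic anhydride may bind the catalyst poorly, which would give low conversion or low ee.

The fallback sets out from 2 and comes back at 4.
- Commercial dimethyl fumarate, a dienophile class for which the same oxazaborolidinium salt is established and which raises no regiochemical question, reacts with 2 to give dimethyl (1S,2S)-3-methylcyclohex-4-ene-1,2-dicarboxylate F3.
- LDA then MeI methylates the less hindered C1 anti to the neighbouring ester and gives dimethyl (1R,2S)-1,3-dimethylcyclohex-4-ene-1,2-dicarboxylate F4.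
- Hot aqueous KOH followed by acid gives the cis-diacid F5.
- Ac2O closes the anhydride as a C7 epimer mixture F6.
- RuHCl(CO)(PPh3)3 converts both epimers into 4.

Step 6 (gold cyclisation). Protodesilylation back to 10, or alkyne hydration, may outrun the closure.

The fallback sets out from 8 and comes back at 12; it replaces the alkyne with an alkene and π-acid catalysis with oxidative palladium chemistry.
- Commercial pent-4-enal is methylenated as in step 3 to 2-methylidenepent-4-enal F7.
- The catalysed cycloaddition with 8 gives the allyl cycloadduct F8.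
- AcCl converts this into (R)-4-oxo-1-(prop-2-en-1-yl)cyclohex-2-ene-1-carbaldehyde F9.
- TBSOTf/Et3N gives the allyl silyl dienol ether F10.
- Pd(OAc)2 (10 mol %) under O2 in DMSO effects cycloalkenylation (5-exo carbopalladation, then β-hydride elimination) to 12.

**Further compounds**
F1 | step 7 | (3aR,7S,7aS)-7-[(1S,2R)-2-formyl-5-oxo-2-(prop-2-yn-1-yl)cyclohexyl]-3a,7-dimethylhexahydro-2-benzofuran-1,3-dione | C#CC[C@]2(C=O)CCC(=O)C[C@H]2[C@]1(C)CCC[C@@]3(C)C(=O)OC(=O)[C@@H]13
F2 | step 7 | C12–C13 tert-butyldimethylsilyl enol ether of F1 | C#CC[C@]2(C=O)CC=C(O[Si](C)(C)C(C)(C)C)C[C@H]2[C@]1(C)CCC[C@@]3(C)C(=O)OC(=O)[C@@H]13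
F3 | step 1 | dimethyl (1S,2S)-3-methylcyclohex-4-ene-1,2-dicarboxylate | CC1C=CC[C@H](C(=O)OC)[C@H]1C(=O)OC
F4 | step 1 | dimethyl (1R,2S)-1,3-dimethylcyclohex-4-ene-1,2-dicarboxylate | CC1C=CC[C@@](C)(C(=O)OC)[C@H]1C(=O)OC
F5 | step 1 | (1R,2S)-1,3-dimethylcyclohex-4-ene-1,2-dicarboxylic acid | CC1C=CC[C@@](C)(C(=O)O)[C@H]1C(=O)O
F6 | step 1 | (3aR,7aS)-3a,7-dimethyl-3a,4,7,7a-tetrahydro-2-benzofuran-1,3-dione (C7 epimer mixture) | CC1C=CC[C@@]2(C)C(=O)OC(=O)[C@@H]12
F7 | step 6 | 2-methylidenepent-4-enal | C=CCC(=C)C=O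
F8 | step 6 | (1R,2R)-4-[(tert-butyldimethylsilyl)oxy]-2-(dimethylamino)-1-(prop-2-en-1-yl)cyclohex-3-ene-1-carbaldehyde | C=CC[C@]1(C=O)CCC(O[Si](C)(C)C(C)(C)C)=C[C@H]1N(C)C
F9 | step 6 | (R)-4-oxo-1-(prop-2-en-1-yl)cyclohex-2-ene-1-carbaldehyde | C=CC[C@]1(C=O)CCC(=O)C=C1
F10 | step 6 | (S)-4-[(tert-butyldimethylsilyl)oxy]-1-(prop-2-en-1-yl)cyclohexa-2,4-diene-1-carbaldehyde | C=CC[C@]1(C=O)CC=C(O[Si](C)(C)C(C)(C)C)C=C1
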